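**Retrosynthetic overview**
- Target ⇒ hydroxyalkyl-p-quinone + 2 MeCHO: both ring C–H stereocentres and both acetates come from one relay Tishchenko hydride transfer (new step), steered only by the side-chain carbinol.
- Quinone ⇒ 2-alkyl-6-methoxyphenol by para-oxidation.
- Phenol ⇒ 2-iodo-6-methoxyphenol + (R)-2-undecyloxirane: the aryl–CH2 bond is made by visible-light nickel/photoredox cross-electrophile coupling.
- Epoxide ⇒ (R)-epichlorohydrin + decylmagnesium bromide; this is the only purchased stereocentre.
- Rings: the six-membered ring is bought as a benzene ring and dearomatised in the last two steps; the only ring made is the oxirane (step 1), opened in step 2.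

Assumption: decylmagnesium bromide (1.0 M in Et2O) and 2-iodo-6-methoxyphenol are taken as catalogue compounds.

Step 1
Reactants: 1 (R)-epichlorohydrin; 2 decylmagnesium bromide
Product: 4 (R)-2-undecyloxirane, via (R)-1-chlorotridecan-2-ol 3 (not isolated)
Conditions: 2 (1.2 equiv), CuI (5 mol %), THF, −40 → 0 °C; then 2 M aq NaOH, 25 °C
Reagents that add atoms: none
Why: Copper-catalysed Grignard opening of the epoxide (SN2 at the unsubstituted CH2) followed by Williamson-type ring closure of chlorohydrin 3; neither event touches the carbinol carbon, so the purchased (R) centre is carried into 4 unchanged.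

Step 2
Reactants: 4 (R)-2-undecyloxirane; 5 2-iodo-6-methoxyphenol
Product: 7 2-[(2R)-2-hydroxytridecyl]-6-methoxyphenol, via (R)-1-iodotridecan-2-ol 6 (not isolated)
Conditions: 4 (1.5 equiv), NiCl2(dme) (10 mol %), 4,4′-di-tert-butyl-2,2′-bipyridine (15 mol %), 2,4,5,6-tetra(carbazol-9-yl)isophthalonitrile (2 mol %), Et3N (4 equiv), Et3N·HI (0.5 equiv), DMA, 450 nm LEDs, 25 °C; aq NaHCO3 work-up
Reagents that add atoms: none
Why: Nickel/photoredox reductive cross-electrophile coupling of an aryl iodide with a terminal aliphatic epoxide: iodide opens 4 at its CH2 to iodohydrin 6, the photoreduced low-valent nickel catalyst adds the C–I bond of 5 and captures the primary radical from 6, and reductive elimination gives the linear aryl–CH2 bond while the carbinol stereocentre stays untouched.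

Step 3
Reactants: 7 2-[(2R)-2-hydroxytridecyl]-6-methoxyphenol
Product: 8 2-[(2R)-2-hydroxytridecyl]-6-methoxycyclohexa-2,5-diene-1,4-dione
Conditions: ON(SO3K)2 (2.5 equiv), KH2PO4, acetone/H2O, 0 → 25 °C
Reagents that add atoms: potassium nitrosodisulfonate, [O]N(S(=O)(=O)[O-])S(=O)(=O)[O-].[K+].[K+]
Why: Teuber oxidation: the phenoxyl radical of this 2,6-disubstituted phenol is trapped at its free para position by a second nitrosodisulfonate radical and loses imidodisulfonate to give the p-quinone; no stereocentre is involved and the secondary alcohol is inert.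

Step 4
Reactants: 8 2-[(2R)-2-hydroxytridecyl]-6-methoxycyclohexa-2,5-diene-1,4-dione
Product: 10 (2R)-1-[(3S,6S)-6-acetoxy-3-hydroxy-5-methoxycyclohexa-1,4-dien-1-yl]tridecan-2-yl acetate, via hydroxydienone monoacetate 9 (not isolated)
Conditions: MeCHO (8 equiv), SmI2 (30 mol %; divalent samarium, stirred with the MeCHO until decolourised to the trivalent samarium alkoxide catalyst), THF, −20 °C, slow addition of 8, dark; pH 7 buffer quench
Reagents that add atoms: acetaldehyde, CC=O
Why: Proposed new method: a samarium-templated relay (double) Tishchenko hydride transfer, in which the side-chain hydroxyl of 8 adds to MeCHO to give a trivalent samarium hemiacetalate whose C–H is delivered intramolecularly (seven-membered array, samarium bridging the hemiacetal oxygen and the C6 carbonyl oxygen, undecyl chain outward, Cβ–H toward the metal) to the Re face of the ring C6 carbonyl, so the side-chain OH becomes its acetate and C6 becomes the (S)-alkoxide 9; that alkoxide adds a second MeCHO, and the new hemiacetal C–H, tethered to the C6 oxygen, can reach C3 only across the ring on the face of the C6–O bond, so hydride enters the Re face of C3 cis to C6–O (trans-diol, 3S) while the C6 oxygen becomes the second acetate and the C3 oxygen stays free; the closest known reactions are the Evans–Tishchenko reduction of β-hydroxy ketones and hydroxyl-directed (Saksena–Evans type) anti reductions of cyclic γ-hydroxy enones, neither shown on a quinone, through a seven-membered array, or as a relay.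

**Compound list**
1 | (R)-epichlorohydrin [(R)-2-(chloromethyl)oxirane] | ClC[C@H]1CO1 | starting material
2 | decylmagnesium bromide | CCCCCCCCCC[Mg]Br | starting material
3 | (R)-1-chlorotridecan-2-ol | ClC[C@H](O)CCCCCCCCCCC | intermediate
4 | (R)-2-undecyloxirane | CCCCCCCCCCC[C@@H]1CO1 | intermediate
5 | 2-iodo-6-methoxyphenol | COc1cccc(I)c1O | starting material
6 | (R)-1-iodotridecan-2-ol | CCCCCCCCCCC[C@H](CI)O | intermediate
7 | 2-[(2R)-2-hydroxytridecyl]-6-methoxyphenol | CCCCCCCCCCC[C@H](Cc1cccc(OC)c1O)O | intermediate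
8 | 2-[(2R)-2-hydroxytridecyl]-6-methoxycyclohexa-2,5-diene-1,4-dione | CCCCCCCCCCC[C@H](CC1=CC(=O)C=C(OC)C1=O)O | intermediate
9 | (2R)-1-[(6S)-6-hydroxy-5-methoxy-3-oxocyclohexa-1,4-dien-1-yl]tridecan-2-yl acetate | CCCCCCCCCCC[C@H](CC1=CC(=O)C=C(OC)[C@H]1O)OC(C)=O | intermediate
10 | (2R)-1-[(3S,6S)-6-acetoxy-3-hydroxy-5-methoxycyclohexa-1,4-dien-1-yl]tridecan-2-yl acetate (CNP0081579.1) | CCCCCCCCCCC[C@H](CC1=C[C@H](O)C=C(OC)[C@H]1OC(C)=O)OC(C)=O | target

**Step count and risks**
Total steps: 4. Longest linear sequence: 4 (from 1).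

Steps most likely to fail:

Step 4 (the new relay reduction) is the main risk. The transient 4-H dienone alkoxide 9 can tautomerise to the hydroquinone, undirected intermolecular hydride transfer to the quinone can compete, and the facial sense at C6 is predicted from a model only and could be low or reversed. The fallback uses known chemistry, sets out from 8 and comes back at 10, but it does not control the ring stereocentres; it relies on separating diastereomers. Acetylate the side-chain hydroxyl (Ac2O, pyridine, 4-(dimethylamino)pyridine) to (2R)-1-(5-methoxy-3,6-dioxocyclohexa-1,4-dien-1-yl)tridecan-2-yl acetate F4. Reduce both quinone carbonyls with the ester-tolerant hydride LiAlH(OtBu)3 in THF at −78 °C and separate by chromatography the trans isomer (2R)-1-[(3S,6S)-3,6-dihydroxy-5-methoxycyclohexa-1,4-dien-1-yl]tridecan-2-yl acetate F5 from its ring diastereomers. Silylate the unhindered C3 hydroxyl (Et3SiCl, imidazole, −20 °C) to (2R)-1-[(3S,6S)-6-hydroxy-5-methoxy-3-(triethylsilyloxy)cyclohexa-1,4-dien-1-yl]tridecan-2-yl acetate F6. Acetylate the hindered C6 hydroxyl (Ac2O, 4-(dimethylamino)pyridine) to (2R)-1-[(3S,6S)-6-acetoxy-5-methoxy-3-(triethylsilyloxy)cyclohexa-1,4-dien-1-yl]tridecan-2-yl acetate F7. Remove the silyl group (Bu4NF/AcOH, THF, 0 °C) to reach 10.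

Step 2 may suffer from the free ortho-phenol: the phenoxide can be oxidised by the excited photocatalyst or bind nickel, and O-alkylation by 6 is possible. The fallback sets out from 4 and comes back at 7 by polar organometallic chemistry. Guaiacol is protected (MOMCl, iPr2NEt) as 1-methoxy-2-(methoxymethoxy)benzene F1. F1 is lithiated ortho to the acetal oxygen (n-BuLi, N,N,N′,N′-tetramethylethylenediamine, THF, 0 °C), and the aryllithium opens 4 at its CH2 (BF3·OEt2, −78 °C) to give (2R)-1-[3-methoxy-2-(methoxymethoxy)phenyl]tridecan-2-ol F2. HCl in MeOH then removes the acetal to give 7.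

Step 3 may give some ortho-quinone or over-oxidation. The fallback sets out from 7 and comes back at 8 electrochemically. Constant-current anodic oxidation (graphite anode, LiClO4, MeOH, 0 °C) gives the quinone monoketal 2-[(2R)-2-hydroxytridecyl]-4,4,6-trimethoxycyclohexa-2,5-dien-1-one F3, which dilute aqueous AcOH in THF hydrolyses to 8.

**Further compounds**
F1 | step 2 | 1-methoxy-2-(methoxymethoxy)benzene | COCOc1ccccc1OC
F2 | step 2 | (2R)-1-[3-methoxy-2-(methoxymethoxy)phenyl]tridecan-2-ol | CCCCCCCCCCC[C@H](Cc1cccc(OC)c1OCOC)O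
F3 | step 3 | 2-[(2R)-2-hydroxytridecyl]-4,4,6-trimethoxycyclohexa-2,5-dien-1-one | CCCCCCCCCCC[C@H](CC1=CC(OC)(OC)C=C(OC)C1=O)O
F4 | step 4 | (2R)-1-(5-methoxy-3,6-dioxocyclohexa-1,4-dien-1-yl)tridecan-2-yl acetate | CCCCCCCCCCC[C@H](CC1=CC(=O)C=C(OC)C1=O)OC(C)=O
F5 | step 4 | (2R)-1-[(3S,6S)-3,6-dihydroxy-5-methoxycyclohexa-1,4-dien-1-yl]tridecan-2-yl acetate | CCCCCCCCCCC[C@H](CC1=C[C@H](O)C=C(OC)[C@H]1O)OC(C)=O
F6 | step 4 | (2R)-1-[(3S,6S)-6-hydroxy-5-methoxy-3-(triethylsilyloxy)cyclohexa-1,4-dien-1-yl]tridecan-2-yl acetate | CCCCCCCCCCC[C@H](CC1=C[C@H](O[Si](CC)(CC)CC)C=C(OC)[C@H]1O)OC(C)=O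
F7 | step 4 | (2R)-1-[(3S,6S)-6-acetoxy-5-methoxy-3-(triethylsilyloxy)cyclohexa-1,4-dien-1-yl]tridecan-2-yl acetate | CCCCCCCCCCC[C@H](CC1=C[C@H](O[Si](CC)(CC)CC)C=C(OC)[C@H]1OC(C)=O)OC(C)=O
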